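**Strategy.** The target is cut at its two aryl–alkyl bonds, between C5 of each benzene-1,3-diol ring and C1/C14 of the tetradecane chain. C5 lies meta to both oxygen-bearing carbons C1 and C3, so it is not a nucleophilic arene position. In 3,5-dimethoxybenzoic acid, however, this same carbon carries the carboxyl group and becomes a carbanion on Birch reduction. In one operation two reduced acid molecules are joined through that carbon to both ends of 1,14-dibromotetradecane, giving the complete C6–C14–C6 skeleton as a bis(1,4-dihydrobenzoic acid). The precursors are simply the acid and the C14 α,ω-dibromide; oxidative loss of CO2 later restores both arenes.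

Key step: step 3

Remark: bisnorstriatol has no stereocentre, stereogenic axis or double-bond isomerism, so the SMILES describes one achiral compound and no step has to set or preserve configuration.

**Step 1**
Reactants: 1 tetradecanedioic acid
Product: 2 tetradecane-1,14-diol
Conditions: BH3·THF (3 equiv), THF, 0 °C → rt; H2O quench
Reagents that add atoms: none
Why: Borane reduction of carboxylic acids, in which the electrophilic hydride takes both CO2H groups through acyloxyboranes to the primary alcohols while the saturated chain offers nothing else to react.

**Step 2**
Reactants: 2 tetradecane-1,14-diol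
Product: 3 1,14-dibromotetradecane
Conditions: 48% aq. HBr (excess), conc. H2SO4, reflux; recrystallisation
Reagents that add atoms: hydrogen bromide, Br
Why: Acid-promoted SN2 substitution of the protonated primary hydroxyl groups by bromide, a standard conversion of long-chain α,ω-diols in which neither elimination nor rearrangement competes at primary carbon.

**Step 3**
Reactants: 4 3,5-dimethoxybenzoic acid (2.5 equiv); 3 1,14-dibromotetradecane (1 equiv)
Product: 7 1,1'-(tetradecane-1,14-diyl)bis(3,5-dimethoxycyclohexa-2,5-diene-1-carboxylic acid), via dilithium dianion 5 (not isolated), via dilithium dicarboxylate 6 (not isolated)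
Conditions: 4, Li (to persistent blue, ca. 2.3 equiv per 4), NH3(l)/THF, −78 °C; piperylene (to colourless); 3 in THF, −78 → −33 °C; NH3 off; ice-water/CH2Cl2, cold 1 M HCl to pH 4–5, 0 °C, immediate extraction; crude 7 used at once
Reagents that add atoms: none
Why: This is a Birch reductive alkylation of a benzoic acid: the carboxylate-bearing ring takes up two electrons and is protonated at C4 (para to the carboxylate) by the ammonium ion formed from the acid's own proton, which leaves both methoxy groups on the two surviving enol ether double bonds and places the carbanionic charge of 5 on C1 next to the carboxylate. Each primary C–Br of 3 is then displaced by C1 in an SN2 step, so both ring C1–chain bonds (to chain C1 and C14) form in one flask and give 6, which careful acidification converts into 7. No ring is closed and no stereocentre arises, because each new quaternary C1 carries two identical ring arms. The selectivity needed is alkylation at C1 rather than through C3 or C5 of the pentadienyl system; the carboxylate secures it by concentrating charge on its α-carbon, and attack at C3/C5 would also have to build a congested oxygen-bearing quaternary centre. Twofold alkylation is secured by the excess of 5 and by THF co-solvent at −33 °C for the lipophilic bromide, and surplus lithium is discharged with piperylene before 3 is added so that the C–Br bonds are not cleaved by electron transfer. Alcohol-free reduction and the absence of an alkoxy group at C4 prevent loss of methoxide, and the cold, two-phase acidification protects the four enol ethers.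

**Step 4**
Reactants: 7 1,1'-(tetradecane-1,14-diyl)bis(3,5-dimethoxycyclohexa-2,5-diene-1-carboxylic acid)
Product: 8 1,14-bis(3,5-dimethoxyphenyl)tetradecane
Conditions: Pb(OAc)4 (1.1 equiv per CO2H), pyridine (cat.), CH2Cl2, 0 °C → rt; crystallisation
Reagents that add atoms: none
Why: Lead tetraacetate oxidative decarboxylation of 1,4-dihydrobenzoic acids, in which each carboxyl group exchanges onto lead(IV) and two-electron fragmentation expels CO2 from C1 to leave a cation stabilised by both methoxy groups that loses the C4 proton, so each ring rearomatises with the chain on the former carboxyl carbon.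

**Step 5**
Reactants: 8 1,14-bis(3,5-dimethoxyphenyl)tetradecane
Product: 9 bisnorstriatol, 5,5'-(tetradecane-1,14-diyl)bis(benzene-1,3-diol)
Conditions: BBr3 (6 equiv), CH2Cl2, −78 °C → rt; ice-water
Reagents that add atoms: none
Why: Lewis-acid cleavage of aryl methyl ethers, in which boron coordinates each ether oxygen and bromide attacks the methyl group by SN2 so that the aryl–O bonds stay intact and hydrolysis on work-up frees the four phenols without touching the alkane chain.

**Compound list**
1 | tetradecanedioic acid | OC(=O)CCCCCCCCCCCCC(=O)O | starting material
2 | tetradecane-1,14-diol | OCCCCCCCCCCCCCCO | intermediate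
3 | 1,14-dibromotetradecane | BrCCCCCCCCCCCCCCBr | intermediate
4 | 3,5-dimethoxybenzoic acid | COc1cc(cc(OC)c1)C(=O)O | starting material
5 | dilithium (3,5-dimethoxycyclohexa-2,5-dien-1-ylidene)methanediolate, the dianion of 1,4-dihydro-3,5-dimethoxybenzoic acid | [Li+].[Li+].COC1=CC(=C([O-])[O-])C=C(OC)C1 | intermediate (not isolated)
6 | dilithium 1,1'-(tetradecane-1,14-diyl)bis(3,5-dimethoxycyclohexa-2,5-diene-1-carboxylate) | [Li+].[Li+].COC1=CC(CCCCCCCCCCCCCCC2(C(=O)[O-])C=C(OC)CC(OC)=C2)(C(=O)[O-])C=C(OC)C1 | intermediate (not isolated)
7 | 1,1'-(tetradecane-1,14-diyl)bis(3,5-dimethoxycyclohexa-2,5-diene-1-carboxylic acid) | COC1=CC(CCCCCCCCCCCCCCC2(C(=O)O)C=C(OC)CC(OC)=C2)(C(=O)O)C=C(OC)C1 | intermediate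
8 | 1,14-bis(3,5-dimethoxyphenyl)tetradecane | COc1cc(OC)cc(CCCCCCCCCCCCCCc2cc(OC)cc(OC)c2)c1 | intermediate
9 | bisnorstriatol, 5,5'-(tetradecane-1,14-diyl)bis(benzene-1,3-diol) | Oc1cc(O)cc(CCCCCCCCCCCCCCc2cc(O)cc(O)c2)c1 | target

**Step count.** Total: 5 steps. Longest linear sequence: 5 steps (1 → 2 → 3 → 7 → 8 → 9); 4 is bought and enters in step 3.

**Steps most likely to fail**

Step 3. The alkylation may stop after only one chain end has reacted, because the half-alkylated, soap-like lithium salt aggregates in ammonia/THF. Unquenched metal may cleave C–Br bonds by electron transfer, and the enol ethers may hydrolyse during acidification. The surplus reduced monoacid left by the excess of 5 is not a concern: carried through step 4 it should end as volatile 1,3-dimethoxybenzene and be removed when 8 is crystallised. Fallback: both aryl–chain bonds are made at the aromatic oxidation level with reversed polarity. Setting out from 3, 1-bromo-3,5-dimethoxybenzene F1 (bought) is converted with magnesium in THF into (3,5-dimethoxyphenyl)magnesium bromide F2. F2 is added slowly to 3 in THF at 0 °C with catalytic FeCl3 and TMEDA, an iron-catalysed Kumada-type coupling of an aryl Grignard reagent with a primary alkyl bromide. Both C–Br bonds should be arylated and the route is rejoined at 8, bypassing step 4.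

Step 4. Lead(IV) may attack the electron-rich enol ether double bonds, or the acetic acid released may hydrolyse them, before the carboxylate fragments. Fallback: the chemical oxidant is replaced by anodic oxidation under basic conditions. Setting out from 7, sodium methoxide (2 equiv) in methanol gives disodium 1,1'-(tetradecane-1,14-diyl)bis(3,5-dimethoxycyclohexa-2,5-diene-1-carboxylate) F3. F3 is electrolysed at a graphite anode at constant current in an undivided cell (non-Kolbe anodic decarboxylation, known for 1,4-dihydrobenzoates). Two-electron oxidation of each carboxylate should expel CO2 and, after proton loss, return the route to 8 with no acid and no electrophilic metal present.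

Step 2. Substitution in the two-phase melt may stay incomplete at one terminus, or acid-catalysed ether formation may link chains; either impurity would act as a chain stopper in step 3. Fallback: the hydroxyl groups are activated and displaced in separate operations. Setting out from 2, MsCl and Et3N in CH2Cl2 at 0 °C give tetradecane-1,14-diyl dimethanesulfonate F4. LiBr in refluxing acetone (Finkelstein-type sulfonate displacement) then returns the route to 3 under non-acidic conditions.

**Further compounds**
F1 | step 3 | 1-bromo-3,5-dimethoxybenzene (bought) | COc1cc(Br)cc(OC)c1
F2 | step 3 | (3,5-dimethoxyphenyl)magnesium bromide | COc1cc(OC)cc([Mg]Br)c1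
F3 | step 4 | disodium 1,1'-(tetradecane-1,14-diyl)bis(3,5-dimethoxycyclohexa-2,5-diene-1-carboxylate) | [Na+].[Na+].COC1=CC(CCCCCCCCCCCCCCC2(C(=O)[O-])C=C(OC)CC(OC)=C2)(C(=O)[O-])C=C(OC)C1
F4 | step 2 | tetradecane-1,14-diyl dimethanesulfonate | CS(=O)(=O)OCCCCCCCCCCCCCCOS(C)(=O)=O
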